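## Retrosynthetic overview

1. Sodwanone B ⇒ enynone 33 by late redox adjustments (C-6 hydroxylation, alkyne hydrogenation, desilylation, triple alcohol oxidation); the diosphenol is the enol of the 6,7-dione.
2. 33 ⇒ C9–C11 bond by Stork–Danheiser addition of the left-half lithium acetylide (from 32, which carries both linker carbons) to the right-half vinylogous ester 16.
3. 16 ⇒ trans-decalin-7,9-dione ⇒ 4,4-dimethyl-Δ5-octalin ⇒ hydroxy-enone 6. Ring B is 2-methylcyclohexane-1,3-dione, desymmetrised by a ketoreductase; ring A is then closed by aldol condensation.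
4. 32 ⇒ bicycle 26, whose oxepane and cyclohexane form together in a diepoxide → epoxonium → allylsilane cascade; the diepoxide comes from Shi epoxidation of acyclic triene 22.
5. Ring order: right half B then A; left half oxepane and carbocycle in one step; the halves are joined last.

Assumptions (one line each):
- Step 3: a Prelog-type ketoreductase picked by panel screening is assumed to reduce the carbonyl that makes the quaternary carbon R; the carbinol configuration is irrelevant because that carbon is re-oxidised in step 11.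
- Step 17: the D-fructose-derived Shi ketone is taken to give (R,R)-epoxides from E-trisubstituted olefins, so its enantiomer is used.
- Locants: right half uses decalin (drimane) numbering (C-10 = quaternary C–Me, C-3/C-4 = oxygenated carbon/CMe2, C-5 = ring fusion, C-7/C-9 = ring-B carbonyl positions); left half uses 1-benzoxepine numbering.

## Right half (steps 1–13)

Step 1
Reactants: 1, 2-methylcyclohexane-1,3-dione; 2, methyl vinyl ketone
Product: 3, 2-methyl-2-(3-oxobutyl)cyclohexane-1,3-dione
Conditions: Et3N (cat.), EtOAc, rt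
Reagents that add atoms: methyl vinyl ketone (2), CC(=O)C=C
Why: Michael addition of the acidic 1,3-dione to the enone gives the prochiral triketone.

Step 2
Reactants: 3
Product: 4, 2-methyl-2-[2-(2-methyl-1,3-dioxolan-2-yl)ethyl]cyclohexane-1,3-dione
Conditions: (TMSOCH2)2, TMSOTf (cat.), CH2Cl2, −78 → −20 °C
Reagents that add atoms: 1,2-bis(trimethylsilyloxy)ethane, C[Si](C)(C)OCCO[Si](C)(C)C
Why: Noyori ketalisation is chemoselective for the unhindered methyl ketone over the two ring carbonyls flanking the quaternary carbon, so the side chain is hidden from the enzyme.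

Step 3
Reactants: 4
Product: 5, (2R,3S)-3-hydroxy-2-methyl-2-[2-(2-methyl-1,3-dioxolan-2-yl)ethyl]cyclohexan-1-one
Conditions: ketoreductase (KRED), NADP+ (cat.), glucose/glucose dehydrogenase, pH 7 phosphate buffer, 5% DMSO, 30 °C
Reagents that add atoms: none
Why: Enzymatic desymmetrising reduction of one enantiotopic carbonyl of the 2,2-disubstituted 1,3-dione sets the quaternary stereocentre (future C-10) and the adjacent carbinol in one catalytic step.

Step 4
Reactants: 5
Product: 6, (4aS,5S)-5-hydroxy-4a-methyl-4,4a,5,6,7,8-hexahydronaphthalen-2(3H)-one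
Conditions: 1 M HCl, THF, rt; then pyrrolidine, AcOH, toluene, 40 °C
Reagents that add atoms: water, O
Why: Ketal hydrolysis then amine-catalysed intramolecular aldol condensation (second half of the Robinson annulation) onto the only remaining ring ketone closes ring A without touching the stereocentres.

Step 5
Reactants: 6
Product: 7, (1S,8aS)-8a-methyl-6-oxo-1,2,3,4,6,7,8,8a-octahydronaphthalen-1-yl pivalate
Conditions: PivCl, pyridine, DMAP, CH2Cl2, rt → 40 °C
Reagents that add atoms: pivaloyl chloride, CC(C)(C)C(=O)Cl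
Why: Acylation masks the C-9 carbinol as a non-enolisable ester that tolerates KOtBu and is later removed reductively.

Step 6
Reactants: 7; 8, iodomethane
Product: 9, (1S,8aS)-5,5,8a-trimethyl-6-oxo-1,2,3,5,6,7,8,8a-octahydronaphthalen-1-yl pivalate
Conditions: KOtBu, t-BuOH, MeI, rt
Reagents that add atoms: iodomethane (8), CI
Why: Deconjugative double α-methylation of the dienolate gives the 4,4-dimethyl-Δ5-3-ketone, the standard outcome for octalones of this type.

Step 7
Reactants: 9
Product: 10, (1S,6S,8aS)-6-hydroxy-5,5,8a-trimethyl-1,2,3,5,6,7,8,8a-octahydronaphthalen-1-yl pivalate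
Conditions: NaBH4, MeOH, 0 °C
Reagents that add atoms: none
Why: Hydride adds from the face opposite the angular methyl to give the 3β-alcohol; this centre is only a temporary mask for the C-3 ketone.

Step 8
Reactants: 10
Product: 11, the 3β-TBS ether of 10
Conditions: TBSOTf, 2,6-lutidine, CH2Cl2, 0 °C
Reagents that add atoms: TBS triflate, CC(C)(C)[Si](C)(C)OS(=O)(=O)C(F)(F)F
Why: Silylation protects the hindered C-3 alcohol through the organometallic and enolate steps that follow.

Step 9
Reactants: 11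
Product: 12, 3β-TBSO-9β-pivaloyloxy-4,4,10-trimethyldecal-5-en-7-one
Conditions: CrO3, 3,5-dimethylpyrazole, CH2Cl2, −20 °C
Reagents that add atoms: chromium trioxide, O=[Cr](=O)=O
Why: Allylic oxidation can only occur at C-7, the sole allylic CH2 (C-4 and C-10 are quaternary).

Step 10
Reactants: 12
Product: 13, 3β-TBSO-9β-hydroxy-4,4,10-trimethyl-5α-decalin-7-one
Conditions: Li (excess), NH3(l)/THF, −78 → −33 °C; NH4Cl
Reagents that add atoms: none
Why: Dissolving-metal enone reduction gives the trans-fused decalone (5-H anti to the angular methyl) and cleaves the pivalate in the same pot; any over-reduced 7-ol converges in step 11.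

Step 11
Reactants: 13
Product: 14, (4aS,6S,8aS)-6-TBSO-5,5,8a-trimethylhexahydronaphthalene-1,3(2H,4H)-dione
Conditions: Dess–Martin periodinane, NaHCO3, CH2Cl2, rt
Reagents that add atoms: none
Why: Dess–Martin oxidation of the β-hydroxy ketone gives the ring-B 1,3-diketone without retro-aldol.

Step 12
Reactants: 14; 8, iodomethane
Product: 15, the 8-methyl-7,9-dione (2-methyl derivative of 14; C-8 epimers/enol)
Conditions: MeI, K2CO3, acetone, reflux
Reagents that add atoms: iodomethane (8), CI
Why: C-alkylation of the cyclic 1,3-diketone occurs at the only doubly activated carbon, C-8.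

Step 13
Reactants: 15
Product: 16, 3β-TBSO-7-isobutoxy-4,4,8,10-tetramethyl-5α-decal-7-en-9-one
Conditions: i-BuOH, PPTS (cat.), benzene, reflux, Dean–Stark
Reagents that add atoms: isobutanol, CC(C)CO
Why: Vinylogous ester formation is regioselective because the alcohol attacks the unhindered C-7 carbonyl, leaving the C-9 carbonyl next to the quaternary carbon.

## Left half (steps 14–25)

Step 14
Reactants: 17, geranyl bromide; 18, methyl acetoacetate
Product: 19, methyl (6E)-7,11-dimethyl-3-oxododeca-6,10-dienoate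
Conditions: 18, NaH then n-BuLi, THF, 0 °C; then 17
Reagents that add atoms: geranyl bromide (17), CC(C)=CCC/C(C)=C/CBr
Why: Weiler alkylation of the acetoacetate dianion occurs at the γ-carbon with the allylic bromide.

Step 15
Reactants: 19
Product: 20, methyl (2Z,6E)-3-[(diethoxyphosphoryl)oxy]-7,11-dimethyldodeca-2,6,10-trienoate
Conditions: NaH, Et2O, 0 °C; ClP(O)(OEt)2
Reagents that add atoms: diethyl chlorophosphate, CCOP(=O)(Cl)OCC
Why: O-phosphorylation of the chelated sodium enolate gives the Z-enol phosphate stereoselectively.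

Step 16
Reactants: 20; 21, (trimethylsilyl)methylmagnesium chloride
Product: 22, methyl (2Z,6E)-7,11-dimethyl-3-[(trimethylsilyl)methyl]dodeca-2,6,10-trienoate
Conditions: Ni(acac)2 (5 mol%), THF, 0 °C → rt
Reagents that add atoms: (trimethylsilyl)methylmagnesium chloride (21), C[Si](C)(C)C[Mg]Cl
Why: Nickel-catalysed Kumada-type coupling of the enol phosphate proceeds with retention, placing CH2SiMe3 cis to the ester.

Step 17
Reactants: 22
Product: 23, (6S,7S,10S)-6,7:10,11-diepoxide of 22
Conditions: L-fructose-derived Shi ketone (30 mol%), Oxone, K2CO3, Bu4NHSO4, MeCN/DMM/aq. buffer (pH 10.5), 0 °C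
Reagents that add atoms: Oxone (potassium peroxymonosulfate), [K+].[O-]S(=O)(=O)OO
Why: Shi asymmetric epoxidation sets the 6,7-epoxide (future C-9a/C-5a) and the 10,11-epoxide under catalyst control, while the electron-poor enoate olefin is untouched.

Step 18
Reactants: 23
Product: 24, the allylic alcohol from ester reduction of 23
Conditions: DIBAL-H, CH2Cl2, −78 °C
Reagents that add atoms: none
Why: DIBAL reduces the enoate to the allylic alcohol at low temperature without opening the trisubstituted epoxides.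

Step 19
Reactants: 24
Product: 25, the allylic acetate of 24
Conditions: Ac2O, Et3N, DMAP, CH2Cl2, 0 °C
Reagents that add atoms: acetic anhydride, CC(=O)OC(C)=O
Why: Acetylation caps the alcohol so it cannot compete as a nucleophile in the cationic cascade.

Step 20
Reactants: 25
Product: 26, [(3S,5aS,6R,9aS)-3-hydroxy-2,2,5a-trimethyl-7-methylidenedecahydro-1-benzoxepin-6-yl]methyl acetate
Conditions: TMSOTf, 2,6-di-tert-butyl-4-methylpyridine, CH2Cl2, −78 °C; then 1 M HCl/THF (cleaves the O–TMS ether)
Reagents that add atoms: none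
Why: Biomimetic oxa-/carbacyclisation: the activated terminal epoxide is opened at its tertiary carbon by the internal epoxide oxygen, and the resulting epoxonium is opened with inversion at C-5a by the allylsilane through a chair transition state. This gives the trans-fused oxepane–cyclohexane, an equatorial C-6 substituent (from the olefin geometry) and the exocyclic methylene (loss of silicon).

Step 21
Reactants: 26
Product: 27, the 3-O-TBS ether of 26
Conditions: TBSOTf, 2,6-lutidine, CH2Cl2, 0 °C
Reagents that add atoms: TBS triflate, CC(C)(C)[Si](C)(C)OS(=O)(=O)C(F)(F)F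
Why: Silylation protects the oxepane carbinol until the final oxidation.

Step 22
Reactants: 27
Product: 28, [(3S,5aS,6R,7R,9aS)-3-TBSO-2,2,5a,7-tetramethyldecahydro-1-benzoxepin-6-yl]methyl acetate
Conditions: H2 (1 atm), PtO2, EtOAc, rt
Reagents that add atoms: none
Why: Heterogeneous hydrogenation adds H2 to the face away from the axial C-5a methyl, giving the axial C-7 methyl cis to the C-6 chain.

Step 23
Reactants: 28
Product: 29, the primary alcohol from 28
Conditions: K2CO3, MeOH, rt
Reagents that add atoms: none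
Why: Mild methanolysis removes the acetate and leaves the hindered TBS ether intact.

Step 24
Reactants: 29
Product: 30, (3S,5aS,6R,7R,9aS)-3-TBSO-2,2,5a,7-tetramethyldecahydro-1-benzoxepine-6-carbaldehyde
Conditions: Dess–Martin periodinane, NaHCO3, CH2Cl2, 0 °C → rt
Reagents that add atoms: none
Why: Buffered Dess–Martin oxidation gives the hindered aldehyde without epimerising C-6.

Step 25
Reactants: 30; 31, dimethyl (1-diazo-2-oxopropyl)phosphonate
Product: 32, (3S,5aS,6S,7R,9aS)-3-TBSO-6-ethynyl-2,2,5a,7-tetramethyldecahydro-1-benzoxepine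
Conditions: 31, K2CO3, MeOH, 0 °C → rt
Reagents that add atoms: Ohira–Bestmann reagent (31), COP(=O)(OC)C(=[N+]=[N-])C(C)=O
Why: Seyferth–Gilbert (Ohira–Bestmann) homologation converts the aldehyde into the terminal alkyne, supplying the second linker carbon.

## Union and endgame (steps 26–30)

Step 26
Reactants: 32; 16
Product: 33, enynone: 3β-TBSO-4,4,8,10-tetramethyl-5α-decal-8-en-7-one carrying at C-9 the ethynyl group attached to C-6 of the left-half bicycle
Conditions: 32, n-BuLi, THF, −78 °C (CeCl3 optional); then 16, −78 → 0 °C; then 1 M HCl, rt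
Reagents that add atoms: water, O
Why: Stork–Danheiser sequence: 1,2-addition of the small, linear acetylide to the C-9 carbonyl, then acid hydrolysis/dehydration transposes the enone to give the 8-methyl-Δ8-7-one with the chain at C-9.

Step 27
Reactants: 33
Product: 34, the 6-hydroxy derivative of 33 (C-6 epimers)
Conditions: LDA, THF, −78 °C; then 2-(phenylsulfonyl)-3-phenyloxaziridine
Reagents that add atoms: Davis oxaziridine, O=S(=O)(c1ccccc1)N1OC1c1ccccc1
Why: Kinetic α′-deprotonation at C-6, followed by Davis enolate hydroxylation; doing this before alkyne reduction means there is no competing γ-CH2.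

Step 28
Reactants: 34
Product: 35, the 6-hydroxy enone with a saturated CH2CH2 linker
Conditions: H2 (1 atm), 10% Pd/C, EtOAc, rt
Reagents that add atoms: none
Why: The alkyne is hydrogenated to the alkane, while the tetrasubstituted enone olefin next to the quaternary carbon is too hindered to reduce.

Step 29
Reactants: 35
Product: 36, triol (3-OH, 6-OH, 3′-OH)
Conditions: 48% aq. HF, MeCN, rt
Reagents that add atoms: none
Why: Acidic fluoride removes both hindered TBS ethers without the base-induced α-ketol chemistry that TBAF could cause.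

Step 30
Reactants: 36
Product: 37, sodwanone B
Conditions: Dess–Martin periodinane (excess), NaHCO3, CH2Cl2, rt
Reagents that add atoms: none
Why: Dess–Martin oxidation converts both secondary alcohols to ketones and the acyloin to the 6,7-dione, which enolises toward C-5 (the only enolisable side) to give the diosphenol.

## Compound list

1 | 2-methylcyclohexane-1,3-dione | CC1C(=O)CCCC1=O | starting material
2 | methyl vinyl ketone | CC(=O)C=C | starting material
3 | 2-methyl-2-(3-oxobutyl)cyclohexane-1,3-dione | CC(=O)CCC1(C)C(=O)CCCC1=O | intermediate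
4 | 2-methyl-2-[2-(2-methyl-1,3-dioxolan-2-yl)ethyl]cyclohexane-1,3-dione | CC1(CCC2(C)C(=O)CCCC2=O)OCCO1 | intermediate
5 | (2R,3S)-3-hydroxy-2-methyl-2-[2-(2-methyl-1,3-dioxolan-2-yl)ethyl]cyclohexan-1-one | CC1(CC[C@]2(C)[C@@H](O)CCCC2=O)OCCO1 | intermediate
6 | (4aS,5S)-5-hydroxy-4a-methyl-4,4a,5,6,7,8-hexahydronaphthalen-2(3H)-one | O=C1CC[C@]2(C)[C@@H](O)CCCC2=C1 | intermediate
7 | (1S,8aS)-8a-methyl-6-oxo-1,2,3,4,6,7,8,8a-octahydronaphthalen-1-yl pivalate | O=C1CC[C@]2(C)[C@@H](OC(=O)C(C)(C)C)CCCC2=C1 | intermediate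
8 | iodomethane | CI | starting material
9 | (1S,8aS)-5,5,8a-trimethyl-6-oxo-1,2,3,5,6,7,8,8a-octahydronaphthalen-1-yl pivalate | O=C1CC[C@]2(C)[C@@H](OC(=O)C(C)(C)C)CCC=C2C1(C)C | intermediate
10 | (1S,6S,8aS)-6-hydroxy-5,5,8a-trimethyl-1,2,3,5,6,7,8,8a-octahydronaphthalen-1-yl pivalate | O[C@H]1CC[C@]2(C)[C@@H](OC(=O)C(C)(C)C)CCC=C2C1(C)C | intermediate
11 | (1S,6S,8aS)-6-TBSO-5,5,8a-trimethyl-1,2,3,5,6,7,8,8a-octahydronaphthalen-1-yl pivalate | CC(C)(C)[Si](C)(C)O[C@H]1CC[C@]2(C)[C@@H](OC(=O)C(C)(C)C)CCC=C2C1(C)C | intermediate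
12 | (1S,6S,8aS)-6-TBSO-5,5,8a-trimethyl-3-oxo-1,2,3,5,6,7,8,8a-octahydronaphthalen-1-yl pivalate | CC(C)(C)[Si](C)(C)O[C@H]1CC[C@]2(C)[C@@H](OC(=O)C(C)(C)C)CC(=O)C=C2C1(C)C | intermediate
13 | (4S,4aS,7S,8aS)-7-TBSO-4-hydroxy-4a,8,8-trimethyloctahydronaphthalen-2(1H)-one | CC(C)(C)[Si](C)(C)O[C@H]1CC[C@]2(C)[C@@H](O)CC(=O)C[C@H]2C1(C)C | intermediate
14 | (4aS,6S,8aS)-6-TBSO-5,5,8a-trimethylhexahydronaphthalene-1,3(2H,4H)-dione | CC(C)(C)[Si](C)(C)O[C@H]1CC[C@]2(C)C(=O)CC(=O)C[C@H]2C1(C)C | intermediate
15 | (4aS,6S,8aS)-6-TBSO-2,5,5,8a-tetramethylhexahydronaphthalene-1,3(2H,4H)-dione (C-2 epimers) | CC(C)(C)[Si](C)(C)O[C@H]1CC[C@]2(C)C(=O)C(C)C(=O)C[C@H]2C1(C)C | intermediate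
16 | (4aS,6S,8aS)-6-TBSO-3-isobutoxy-2,5,5,8a-tetramethyl-4a,5,6,7,8,8a-hexahydronaphthalen-1(4H)-one | CC(C)(C)[Si](C)(C)O[C@H]1CC[C@]2(C)C(=O)C(C)=C(OCC(C)C)C[C@H]2C1(C)C | intermediate
17 | geranyl bromide | CC(C)=CCC/C(C)=C/CBr | starting material
18 | methyl acetoacetate | COC(=O)CC(C)=O | starting material
19 | methyl (6E)-7,11-dimethyl-3-oxododeca-6,10-dienoate | COC(=O)CC(=O)CC/C=C(\C)CCC=C(C)C | intermediate
20 | methyl (2Z,6E)-3-[(diethoxyphosphoryl)oxy]-7,11-dimethyldodeca-2,6,10-trienoate | CCOP(=O)(OCC)O/C(CC/C=C(\C)CCC=C(C)C)=C\C(=O)OC | intermediate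
21 | (trimethylsilyl)methylmagnesium chloride | C[Si](C)(C)C[Mg]Cl | starting material
22 | methyl (2Z,6E)-7,11-dimethyl-3-[(trimethylsilyl)methyl]dodeca-2,6,10-trienoate | COC(=O)/C=C(\C[Si](C)(C)C)CC/C=C(\C)CCC=C(C)C | intermediate
23 | methyl (2Z)-5-[(2S,3S)-3-{2-[(2S)-3,3-dimethyloxiran-2-yl]ethyl}-3-methyloxiran-2-yl]-3-[(trimethylsilyl)methyl]pent-2-enoate | COC(=O)/C=C(\C[Si](C)(C)C)CC[C@@H]1O[C@@]1(C)CC[C@@H]1OC1(C)C | intermediate
24 | (2Z)-5-[(2S,3S)-3-{2-[(2S)-3,3-dimethyloxiran-2-yl]ethyl}-3-methyloxiran-2-yl]-3-[(trimethylsilyl)methyl]pent-2-en-1-ol | OC/C=C(\C[Si](C)(C)C)CC[C@@H]1O[C@@]1(C)CC[C@@H]1OC1(C)C | intermediate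
25 | acetate of 24 | CC(=O)OC/C=C(\C[Si](C)(C)C)CC[C@@H]1O[C@@]1(C)CC[C@@H]1OC1(C)C | intermediate
26 | [(3S,5aS,6R,9aS)-3-hydroxy-2,2,5a-trimethyl-7-methylidenedecahydro-1-benzoxepin-6-yl]methyl acetate | CC(=O)OC[C@@H]1C(=C)CC[C@@H]2OC(C)(C)[C@@H](O)CC[C@]21C | intermediate
27 | [(3S,5aS,6R,9aS)-3-TBSO-2,2,5a-trimethyl-7-methylidenedecahydro-1-benzoxepin-6-yl]methyl acetate | CC(=O)OC[C@@H]1C(=C)CC[C@@H]2OC(C)(C)[C@@H](O[Si](C)(C)C(C)(C)C)CC[C@]21C | intermediate
28 | [(3S,5aS,6R,7R,9aS)-3-TBSO-2,2,5a,7-tetramethyldecahydro-1-benzoxepin-6-yl]methyl acetate | CC(=O)OC[C@@H]1[C@H](C)CC[C@@H]2OC(C)(C)[C@@H](O[Si](C)(C)C(C)(C)C)CC[C@]21C | intermediate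
29 | [(3S,5aS,6R,7R,9aS)-3-TBSO-2,2,5a,7-tetramethyldecahydro-1-benzoxepin-6-yl]methanol | OC[C@@H]1[C@H](C)CC[C@@H]2OC(C)(C)[C@@H](O[Si](C)(C)C(C)(C)C)CC[C@]21C | intermediate
30 | (3S,5aS,6R,7R,9aS)-3-TBSO-2,2,5a,7-tetramethyldecahydro-1-benzoxepine-6-carbaldehyde | O=C[C@@H]1[C@H](C)CC[C@@H]2OC(C)(C)[C@@H](O[Si](C)(C)C(C)(C)C)CC[C@]21C | intermediate
31 | dimethyl (1-diazo-2-oxopropyl)phosphonate (Ohira–Bestmann reagent) | COP(=O)(OC)C(=[N+]=[N-])C(C)=O | starting material
32 | (3S,5aS,6S,7R,9aS)-3-TBSO-6-ethynyl-2,2,5a,7-tetramethyldecahydro-1-benzoxepine | C#C[C@@H]1[C@H](C)CC[C@@H]2OC(C)(C)[C@@H](O[Si](C)(C)C(C)(C)C)CC[C@]21C | intermediate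
33 | enynone: 3β-TBSO-4,4,8,10-tetramethyl-5α-decal-8-en-7-one bearing at C-9 the ethynyl-linked left-half bicycle (3′-OTBS) | CC1=C(C#C[C@@H]2[C@H](C)CC[C@@H]3OC(C)(C)[C@@H](O[Si](C)(C)C(C)(C)C)CC[C@]32C)[C@@]2(C)CC[C@H](O[Si](C)(C)C(C)(C)C)C(C)(C)[C@@H]2CC1=O | intermediate
34 | 6-hydroxy derivative of 33 (C-6 epimers) | CC1=C(C#C[C@@H]2[C@H](C)CC[C@@H]3OC(C)(C)[C@@H](O[Si](C)(C)C(C)(C)C)CC[C@]32C)[C@@]2(C)CC[C@H](O[Si](C)(C)C(C)(C)C)C(C)(C)[C@@H]2C(O)C1=O | intermediate
35 | 6-hydroxy-Δ8-7-one with saturated CH2CH2 linker, bis-TBS ether | CC1=C(CC[C@@H]2[C@H](C)CC[C@@H]3OC(C)(C)[C@@H](O[Si](C)(C)C(C)(C)C)CC[C@]32C)[C@@]2(C)CC[C@H](O[Si](C)(C)C(C)(C)C)C(C)(C)[C@@H]2C(O)C1=O | intermediate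
36 | triol (3β-OH, 6-OH, 3′-OH) of the Δ8-7-one | CC1=C(CC[C@@H]2[C@H](C)CC[C@@H]3OC(C)(C)[C@@H](O)CC[C@]32C)[C@@]2(C)CC[C@H](O)C(C)(C)[C@@H]2C(O)C1=O | intermediate
37 | sodwanone B | CC1=C(CC[C@@H]2[C@H](C)CC[C@@H]3OC(C)(C)C(=O)CC[C@]32C)[C@@]2(C)CCC(=O)C(C)(C)C2=C(O)C1=O | target

## Summary

Total steps: 30.
Longest linear sequence: 18 (steps 1–13, then 26–30); the left-half branch is 12 steps before the union.

Steps most likely to fail, with fallbacks:

1. Step 20 (diepoxide → epoxonium → allylsilane cascade; the combination of this terminator with the oxa-/carbacyclisation is the least precedented step). Fallback: build the rings stepwise. Mask the terminal olefin as its 10,11-diol acetonide (terminal-selective Sharpless dihydroxylation), epoxidise only the 6,7-olefin, close the carbocycle by Lewis-acid epoxide–allylsilane cyclisation, then convert the diol to the epoxide and close the oxepane by 7-endo etherification from the C-9a hydroxyl.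

2. Step 3 (the ketoreductase must be found by screening and must show the required carbonyl discrimination on 4). Fallback: set the quaternary centre by organocatalytic (proline-type) intramolecular aldol cyclisation of triketone 3 to (S)-Wieland–Miescher ketone, then chemoselective NaBH4 reduction of the saturated ketone to rejoin the route at 6.

3. Step 27 (kinetic α′-enolisation at the hindered C-6 of a late, precious intermediate). Fallback: introduce the C-6 oxygen before the union. The dianion of dione 15 (2 equiv LDA) can only react at C-6 (its sole γ-position) with the Davis reagent; the alcohol is then protected as a TBS ether and carried through enol-ether formation and the Stork–Danheiser coupling.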